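The route rests on cutting the O1–C2 bond of ring C and, with it, the C8–prenyl bond of ring A. O1 sits on C8a, directly beside prenyl-bearing C8, which is the retron of an aromatic Claisen rearrangement, and C2 lies β to the C4 carbonyl. The key step heats a fully protected chalcone whose future O1 carries a 1,1-dimethylallyl group: the [3,3] shift delivers prenyl to C8 and unveils the one phenol that can close. A chiral bifunctional thiourea then effects 6-endo oxa-Michael closure to the (2S)-flavanone. The precursor is made from 2-methylresorcinol by borylation–oxidation, O-tert-prenylation, ortho-lithiation–acetylation and aldol condensation.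

Key step: step 7

Assumption: the quinidine-derived bifunctional thiourea is taken to deliver the (2S) flavanone; if the sense of induction were opposite, its quinine-derived pseudoenantiomer would be used in the same step.

Step 1
Reactants: 1 2-methylresorcinol
Product: 2 1,3-bis(methoxymethoxy)-2-methylbenzene
Conditions: NaH (2.2 equiv), MOMCl (2.2 equiv), DMF, 0 °C to rt
Reagents that add atoms: chloromethyl methyl ether, COCCl
Why: Williamson-type O-alkylation of both phenoxides (MOM protection) on a symmetric diol, so no selectivity question arises.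

Step 2
Reactants: 2 1,3-bis(methoxymethoxy)-2-methylbenzene
Product: 4 3,5-bis(methoxymethoxy)-4-methylphenol, via arylboronate 3 (not isolated)
Conditions: [Ir(OMe)(cod)]2 (1.5 mol %), dtbpy (3 mol %), B2pin2 (0.6 equiv), THF, 80 °C; then aq. H2O2, NaOH, 0 °C
Reagents that add atoms: hydrogen peroxide, OO; bis(pinacolato)diboron, CC1(C)OB(OC1(C)C)B1OC(C)(C)C(C)(C)O1 (boron carried in intermediate 3 only)
Why: Sterically governed iridium-catalysed C–H borylation should take the only ring C–H without an ortho substituent (para to the methyl group), and oxidative hydroxydeboronation then gives the phenol that becomes O1.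

Step 3
Reactants: 5 2-methylbut-3-en-2-ol
Product: 6 tert-butyl 2-methylbut-3-en-2-yl carbonate
Conditions: n-BuLi, THF, −78 °C; then Boc2O, −78 °C to rt
Reagents that add atoms: di-tert-butyl dicarbonate, CC(C)(C)OC(=O)OC(=O)OC(C)(C)C
Why: Alkoxycarbonylation of the lithium alkoxide of a tertiary allylic alcohol with Boc2O should give the mixed carbonate.

Step 4
Reactants: 4 3,5-bis(methoxymethoxy)-4-methylphenol; 6 tert-butyl 2-methylbut-3-en-2-yl carbonate
Product: 7 1,3-bis(methoxymethoxy)-2-methyl-5-[(2-methylbut-3-en-2-yl)oxy]benzene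
Conditions: Pd(PPh3)4 (5 mol %), THF, 0 °C
Reagents that add atoms: none
Why: In this decarboxylative Tsuji–Trost O-allylation, zerovalent palladium ionises the carbonate to a 1,1-dimethyl-π-allyl complex and the phenoxide should attack the more substituted terminus under kinetic control, giving the branched aryl ether.

Step 5
Reactants: 7 1,3-bis(methoxymethoxy)-2-methyl-5-[(2-methylbut-3-en-2-yl)oxy]benzene
Product: 9 1-{2,4-bis(methoxymethoxy)-3-methyl-6-[(2-methylbut-3-en-2-yl)oxy]phenyl}ethan-1-one, via aryllithium 8 (not isolated)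
Conditions: n-BuLi (1.1 equiv), THF, 0 °C; then MeC(O)N(OMe)Me, −78 to 0 °C; aq. NH4Cl
Reagents that add atoms: N-methoxy-N-methylacetamide, CC(=O)N(C)OC; n-butyllithium, [Li]CCCC (lithium carried in intermediate 8 only)
Why: Directed ortho-metalation should occur at a ring C–H flanked by the MOM ether and the allyloxy oxygen (the two such sites are equivalent by symmetry), and Weinreb ketone synthesis then places the acetyl group between the future O1 and the future 5-oxygen.

Step 6
Reactants: 9 1-{2,4-bis(methoxymethoxy)-3-methyl-6-[(2-methylbut-3-en-2-yl)oxy]phenyl}ethan-1-one; 10 4-(methoxymethoxy)benzaldehyde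
Product: 11 (E)-1-{2,4-bis(methoxymethoxy)-3-methyl-6-[(2-methylbut-3-en-2-yl)oxy]phenyl}-3-[4-(methoxymethoxy)phenyl]prop-2-en-1-one
Conditions: KOH, EtOH/H2O, rt
Reagents that add atoms: none
Why: Claisen–Schmidt aldol condensation with E1cB dehydration should give the E-enone, and with no free phenol present the chalcone cannot cyclise prematurely.

Step 7
Reactants: 11 (E)-1-{2,4-bis(methoxymethoxy)-3-methyl-6-[(2-methylbut-3-en-2-yl)oxy]phenyl}-3-[4-(methoxymethoxy)phenyl]prop-2-en-1-one
Product: 14 (2S)-5,7-bis(methoxymethoxy)-2-[4-(methoxymethoxy)phenyl]-6-methyl-8-(3-methylbut-2-en-1-yl)-2,3-dihydro-4H-chromen-4-one, via dienone 12 (not isolated), via hydroxychalcone 13 (not isolated)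
Conditions: PhMe (degassed, dilute), 100 °C; then −20 °C, 3,5-bis(trifluoromethyl)phenyl thiourea of 9-amino(9-deoxy)epiquinidine (10 mol %)
Reagents that add atoms: none
Why: Heating triggers a [3,3]-sigmatropic shift of the 1,1-dimethylallyl group from oxygen to the only free ortho carbon with allylic inversion, so it arrives as the linear prenyl group, and dienone 12 tautomerises to phenol 13; on cooling, the catalyst's quinuclidine activates the phenol while the thiourea binds the enone carbonyl, and the oxygen adds to the β-carbon. The closest known reaction types are the aromatic Claisen rearrangement of aryl tert-prenyl ethers and the organocatalytic asymmetric cyclisation of 2'-hydroxychalcones to flavanones. Ring C closes in the 6-endo-trig mode (intramolecular oxa-Michael addition), forming the O1–C2 bond. The C2 stereocentre is set by the chiral catalyst through enantioface selection at the β-carbon, as no other stereocentre is present. The step needs regiocontrol over which oxygen flanking the acyl group closes and where the prenyl group lands; both are secured because the sigmatropic shift frees exactly one phenol and places prenyl on the carbon next to it, while the other flanking oxygen is a MOM ether. It also needs the uncatalysed thermal closure of 13 to stay slow, which the neutral aprotic medium and the chelated phenol should favour.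

Step 8
Reactants: 14 (2S)-5,7-bis(methoxymethoxy)-2-[4-(methoxymethoxy)phenyl]-6-methyl-8-(3-methylbut-2-en-1-yl)-2,3-dihydro-4H-chromen-4-one
Product: 15 6-methyl-8-prenylnaringenin, (2S)-5,7-dihydroxy-2-(4-hydroxyphenyl)-6-methyl-8-(3-methylbut-2-en-1-yl)-2,3-dihydro-4H-chromen-4-one
Conditions: HCl (3 M aq.), MeOH, 40 °C
Reagents that add atoms: none
Why: Acid-catalysed acetal solvolysis should remove all three MOM groups without base, so C2 is not epimerised by ring opening, and the moderate acidity should spare the prenyl group.

Compound list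
1 | 2-methylresorcinol (2-methylbenzene-1,3-diol) | Cc1c(O)cccc1O | starting material
2 | 1,3-bis(methoxymethoxy)-2-methylbenzene | Cc1c(OCOC)cccc1OCOC | intermediate
3 | 2-[3,5-bis(methoxymethoxy)-4-methylphenyl]-4,4,5,5-tetramethyl-1,3,2-dioxaborolane (arylboronate) | Cc1c(OCOC)cc(B2OC(C)(C)C(C)(C)O2)cc1OCOC | intermediate
4 | 3,5-bis(methoxymethoxy)-4-methylphenol | Cc1c(OCOC)cc(O)cc1OCOC | intermediate
5 | 2-methylbut-3-en-2-ol | CC(C)(O)C=C | starting material
6 | tert-butyl 2-methylbut-3-en-2-yl carbonate | CC(C)(C)OC(=O)OC(C)(C)C=C | intermediate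
7 | 1,3-bis(methoxymethoxy)-2-methyl-5-[(2-methylbut-3-en-2-yl)oxy]benzene | Cc1c(OCOC)cc(OC(C)(C)C=C)cc1OCOC | intermediate
8 | {2,4-bis(methoxymethoxy)-3-methyl-6-[(2-methylbut-3-en-2-yl)oxy]phenyl}lithium (aryllithium) | Cc1c(OCOC)cc(OC(C)(C)C=C)c([Li])c1OCOC | intermediate
9 | 1-{2,4-bis(methoxymethoxy)-3-methyl-6-[(2-methylbut-3-en-2-yl)oxy]phenyl}ethan-1-one | Cc1c(OCOC)cc(OC(C)(C)C=C)c(C(C)=O)c1OCOC | intermediate
10 | 4-(methoxymethoxy)benzaldehyde | COCOc1ccc(C=O)cc1 | starting material
11 | (E)-1-{2,4-bis(methoxymethoxy)-3-methyl-6-[(2-methylbut-3-en-2-yl)oxy]phenyl}-3-[4-(methoxymethoxy)phenyl]prop-2-en-1-one | Cc1c(OCOC)cc(OC(C)(C)C=C)c(C(=O)/C=C/c2ccc(OCOC)cc2)c1OCOC | intermediate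
12 | 2-{(2E)-3-[4-(methoxymethoxy)phenyl]prop-2-enoyl}-3,5-bis(methoxymethoxy)-4-methyl-6-(3-methylbut-2-en-1-yl)cyclohexa-2,4-dien-1-one (dienone, racemic at C6) | O=C1C(CC=C(C)C)C(OCOC)=C(C)C(OCOC)=C1C(=O)/C=C/c1ccc(OCOC)cc1 | intermediate
13 | (E)-1-[2-hydroxy-4,6-bis(methoxymethoxy)-5-methyl-3-(3-methylbut-2-en-1-yl)phenyl]-3-[4-(methoxymethoxy)phenyl]prop-2-en-1-one (hydroxychalcone) | Cc1c(OCOC)c(CC=C(C)C)c(O)c(C(=O)/C=C/c2ccc(OCOC)cc2)c1OCOC | intermediate
14 | (2S)-5,7-bis(methoxymethoxy)-2-[4-(methoxymethoxy)phenyl]-6-methyl-8-(3-methylbut-2-en-1-yl)-2,3-dihydro-4H-chromen-4-one | CC(C)=CCc1c(OCOC)c(C)c(OCOC)c2c1O[C@H](c1ccc(OCOC)cc1)CC2=O | intermediate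
15 | 6-methyl-8-prenylnaringenin, (2S)-5,7-dihydroxy-2-(4-hydroxyphenyl)-6-methyl-8-(3-methylbut-2-en-1-yl)-2,3-dihydro-4H-chromen-4-one | CC(C)=CCc1c(O)c(C)c(O)c2c1O[C@H](c1ccc(O)cc1)CC2=O | target

Total step count: 8. Longest linear sequence: 7 steps (steps 1, 2, 4, 5, 6, 7 and 8; step 3 prepares the carbonate for step 4).

Steps most likely to fail

Step 7. Enantioface discrimination in the oxa-Michael closure may be insufficient. It would be eroded further by uncatalysed thermal ring closure during the Claisen stage and by reversible ring opening under the basic catalyst. The fallback separates ring closure from enantiocontrol and sets out from 11. Heating in toluene gives hydroxychalcone 13, which is closed without a chiral catalyst (NaOAc, EtOH, reflux) to the racemic flavanone F1. Kinetic resolution by asymmetric transfer hydrogenation (RuCl[(R,R)-TsDPEN](p-cymene), HCO2H/Et3N, EtOAc, rt) should then reduce the (2R) enantiomer to the cis-(2R,4R)-flavan-4-ol F2 and leave the (2S)-flavanone, which is separated by chromatography. The route is rejoined at 14. The same resolution could also raise the enantiopurity of partly enriched 14 from step 7.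

Step 4. The phenoxide may attack the less substituted allyl terminus or react through a ring carbon (C-allylation), and the branched ether may re-ionise and isomerise under the palladium catalyst. The fallback sets out from 4. Copper-catalysed propargylation (3-chloro-3-methylbut-1-yne, CuCl2·2H2O cat., DBU, MeCN, 0 °C) should give the aryl 1,1-dimethylpropargyl ether F3. Semi-hydrogenation (H2, Pd/CaCO3 poisoned with Pb(OAc)2, quinoline, EtOAc) then gives the 1,1-dimethylallyl ether, rejoining the route at 7.

Step 5. Lateral deprotonation of the ring methyl group, attack of the base on the allyl ether, or enolisation of the amide in place of addition may compete. The fallback sets out from 7 and fixes the metalation site by electrophilic substitution instead of deprotonation. Mono-iodination of the electron-rich ring (NIS, MeCN, 0 °C) should give the aryl iodide F4. Iodine–lithium exchange (n-BuLi, THF, −78 °C) gives aryllithium 8 at a temperature where lateral lithiation does not compete, and acylation with N-methoxy-N-methylacetamide rejoins the route at 9.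

Further compounds
F1 | step 7 | racemic 5,7-bis(methoxymethoxy)-2-[4-(methoxymethoxy)phenyl]-6-methyl-8-(3-methylbut-2-en-1-yl)-2,3-dihydro-4H-chromen-4-one | CC(C)=CCc1c(OCOC)c(C)c(OCOC)c2c1OC(c1ccc(OCOC)cc1)CC2=O
F2 | step 7 | (2R,4R)-5,7-bis(methoxymethoxy)-2-[4-(methoxymethoxy)phenyl]-6-methyl-8-(3-methylbut-2-en-1-yl)-3,4-dihydro-2H-chromen-4-ol | CC(C)=CCc1c(OCOC)c(C)c(OCOC)c2c1O[C@@H](c1ccc(OCOC)cc1)C[C@H]2O
F3 | step 4 | 1,3-bis(methoxymethoxy)-2-methyl-5-[(2-methylbut-3-yn-2-yl)oxy]benzene | Cc1c(OCOC)cc(OC(C)(C)C#C)cc1OCOC
F4 | step 5 | 2-iodo-3,5-bis(methoxymethoxy)-4-methyl-1-[(2-methylbut-3-en-2-yl)oxy]benzene | Cc1c(OCOC)cc(OC(C)(C)C=C)c(I)c1OCOC
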